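**Plan**

1. Atom labels follow germacrane numbering: lactone O–C6, ring-fusion C7, acyloxy carbon C8, C9, C10 (CO2Me = C14)=C1, C2, C3, C4 (C15H2OH), C5, and C11(=C13)–C12 in the lactone. Retrosynthetic cuts, in order: the C15 O–Si bond and the C8–O ester (made with inversion); the ring bond C7–C8; the butenolide double bond C7=C11 together with the ester C12–O6; C1=C10; C3–C4.
2. Enabling feature: in the α-methylene-γ-lactone, C13=C11–C7 is an allyl unit whose inner end C7 is bonded to the carbinol carbon C8 of the ten-membered ring. Moving the double bond into the five-membered ring (C7=C11, bromide on C13) and opening C7–C8 leaves a 3-(bromomethyl)butenolide tethered through C5–C4–C3–C2–C1=C10–C9 to a C8 aldehyde.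
3. Forward: the C1–C7 chain with C15 is built on a γ-vinyl-γ-butyrolactone template that is cut open with LiAlH4; a Wittig reaction adds C8–C10 and C14; metathesis closes the butenolide (first ring); the CrCl2-mediated allylation closes the cyclodecene (second ring) and returns the exocyclic methylene; esterification and desilylation finish.
4. Stereochemistry: C6 from the chiral-pool hydroxymethyl butyrolactone; C4 by trans alkylation on the lactone template; C7 by addition anti to C5 across the butenolide; C8 by the chair transition state of the allylation (8α-OH), then inverted in the Mitsunobu esterification; the side-chain center from the purchased (R)-acid; the C1=C10 geometry from the stabilized ylide.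

Key step: step 13

Remark on the chemistry: the iodo acetal used in step 3 and the (R)-configured acid used in step 14 are taken as purchasable (the iodide is otherwise one halide exchange from the commercial bromo acetal). TBS = tert-butyldimethylsilyl, TBDPS = tert-butyldiphenylsilyl.

**Route**

Step 1
Reactants: 1 (5R)-5-(hydroxymethyl)oxolan-2-one
Product: 2 (2R)-5-oxooxolane-2-carbaldehyde
Conditions: Dess–Martin periodinane, CH2Cl2, 0 → 25 °C; used crude
Reagents that add atoms: none
Why: Dess–Martin oxidation takes the primary alcohol to the aldehyde under neutral conditions, so the oxygen-bearing stereocenter next to the new carbonyl is not enolized.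

Step 2
Reactants: 2 (2R)-5-oxooxolane-2-carbaldehyde
Product: 3 (5R)-5-ethenyloxolan-2-one
Conditions: Ph3PCH3Br, KN(SiMe3)2, THF, −78 → 0 °C
Reagents that add atoms: methyltriphenylphosphonium bromide, C[P+](c1ccccc1)(c1ccccc1)c1ccccc1.[Br-]
Why: Wittig methylenation at low temperature should convert the aldehyde to the vinyl group (C7 and the carbon later lost as ethylene) faster than it enolizes, so C6 keeps its R configuration.

Step 3
Reactants: 3 (5R)-5-ethenyloxolan-2-one; 4 2-(2-iodoethyl)-1,3-dioxolane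
Product: 6 (3S,5R)-3-[2-(1,3-dioxolan-2-yl)ethyl]-5-ethenyloxolan-2-one, via lithium enolate 5 (not isolated)
Conditions: LiN(i-Pr)2, THF, −78 °C; then 4, DMPU, −78 → −30 °C
Reagents that add atoms: none
Why: Enolate alkylation (SN2 on the primary iodide) should occur on the ring face opposite the γ-vinyl group, forming C3–C4 and setting C4 trans to the C6 substituent (3S), with DMPU speeding the slow substitution.

Step 4
Reactants: 6 (3S,5R)-3-[2-(1,3-dioxolan-2-yl)ethyl]-5-ethenyloxolan-2-one
Product: 7 (2S,4R)-2-[2-(1,3-dioxolan-2-yl)ethyl]hex-5-ene-1,4-diol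
Conditions: LiAlH4, THF, 0 °C; aqueous work-up
Reagents that add atoms: none
Why: Hydride reduction opens the lactone template to the 1,4-diol, freeing C15 as CH2OH and O6 as the allylic alcohol without touching the acetal, the alkene or either stereocenter.

Step 5
Reactants: 7 (2S,4R)-2-[2-(1,3-dioxolan-2-yl)ethyl]hex-5-ene-1,4-diol
Product: 8 (3R,5S)-6-{[tert-butyl(diphenyl)silyl]oxy}-5-[2-(1,3-dioxolan-2-yl)ethyl]hex-1-en-3-ol
Conditions: TBDPSCl, imidazole, CH2Cl2, 0 °C
Reagents that add atoms: tert-butyl(chloro)diphenylsilane, CC(C)(C)[Si](Cl)(c1ccccc1)c1ccccc1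
Why: Silylation with the bulky chlorosilane should be selective for the primary C15 hydroxyl over the secondary allylic one.

Step 6
Reactants: 8 (3R,5S)-6-{[tert-butyl(diphenyl)silyl]oxy}-5-[2-(1,3-dioxolan-2-yl)ethyl]hex-1-en-3-ol
Product: 9 (4S,6R)-4-({[tert-butyl(diphenyl)silyl]oxy}methyl)-6-hydroxyoct-7-enal
Conditions: 1 M aq HCl, THF, 25 °C
Reagents that add atoms: water, O
Why: Acid-catalysed acetal hydrolysis frees the C1 aldehyde, while the TBDPS ether and the allylic alcohol withstand dilute acid at room temperature.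

Step 7
Reactants: 10 methyl 2-(triphenyl-λ5-phosphanylidene)acetate (2 equiv); 11 tert-butyl(2-iodoethoxy)dimethylsilane
Product: 13 methyl 4-{[tert-butyl(dimethyl)silyl]oxy}-2-(triphenyl-λ5-phosphanylidene)butanoate, via phosphonium iodide 12 (not isolated)
Conditions: MeCN, reflux
Reagents that add atoms: none
Why: C-alkylation of the stabilized ylide by the primary iodide gives the phosphonium salt, which the second equivalent of 10 deprotonates (transylidation) to the substituted ylide carrying C8, C9, C10 and C14.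

Step 8
Reactants: 9 (4S,6R)-4-({[tert-butyl(diphenyl)silyl]oxy}methyl)-6-hydroxyoct-7-enal; 13 methyl 4-{[tert-butyl(dimethyl)silyl]oxy}-2-(triphenyl-λ5-phosphanylidene)butanoate
Product: 14 methyl (2E,6S,8R)-2-(2-{[tert-butyl(dimethyl)silyl]oxy}ethyl)-6-({[tert-butyl(diphenyl)silyl]oxy}methyl)-8-hydroxydeca-2,9-dienoate
Conditions: toluene, 80 °C
Reagents that add atoms: none
Why: Wittig olefination with the α-substituted stabilized ylide should give the trisubstituted enoate with C2 trans to the ester (the C1=C10 geometry of the target) and tolerates the free alcohol.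

Step 9
Reactants: 14 methyl (2E,6S,8R)-2-(2-{[tert-butyl(dimethyl)silyl]oxy}ethyl)-6-({[tert-butyl(diphenyl)silyl]oxy}methyl)-8-hydroxydeca-2,9-dienoate; 15 2-(bromomethyl)prop-2-enoic acid
Product: 16 methyl (2E,6S,8R)-8-{[2-(bromomethyl)prop-2-enoyl]oxy}-2-(2-{[tert-butyl(dimethyl)silyl]oxy}ethyl)-6-({[tert-butyl(diphenyl)silyl]oxy}methyl)deca-2,9-dienoate
Conditions: DCC, DMAP (cat.), CH2Cl2, 0 °C
Reagents that add atoms: none
Why: Steglich esterification acylates the only free hydroxyl (O6) and brings in C11, C12 and C13 with the bromide already in place, the low temperature and catalytic DMAP limiting substitution at the allylic bromide.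

Step 10
Reactants: 16 methyl (2E,6S,8R)-8-{[2-(bromomethyl)prop-2-enoyl]oxy}-2-(2-{[tert-butyl(dimethyl)silyl]oxy}ethyl)-6-({[tert-butyl(diphenyl)silyl]oxy}methyl)deca-2,9-dienoate
Product: 17 methyl (2E,6S)-7-[(2R)-4-(bromomethyl)-5-oxo-2,5-dihydrofuran-2-yl]-2-(2-{[tert-butyl(dimethyl)silyl]oxy}ethyl)-6-({[tert-butyl(diphenyl)silyl]oxy}methyl)hept-2-enoate
Conditions: second-generation Grubbs catalyst (5 mol%), CH2Cl2, 40 °C, 5 mM
Reagents that add atoms: none
Why: Ring-closing metathesis between the vinyl group and the 1,1-disubstituted acrylate closes the five-membered butenolide (C7=C11) with loss of ethylene, while the trisubstituted, ester-bearing C1=C10 alkene is too hindered and electron-poor to take part.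

Step 11
Reactants: 17 methyl (2E,6S)-7-[(2R)-4-(bromomethyl)-5-oxo-2,5-dihydrofuran-2-yl]-2-(2-{[tert-butyl(dimethyl)silyl]oxy}ethyl)-6-({[tert-butyl(diphenyl)silyl]oxy}methyl)hept-2-enoate
Product: 18 methyl (2E,6S)-7-[(2R)-4-(bromomethyl)-5-oxo-2,5-dihydrofuran-2-yl]-6-({[tert-butyl(diphenyl)silyl]oxy}methyl)-2-(2-hydroxyethyl)hept-2-enoate
Conditions: camphorsulfonic acid (cat.), MeOH/CH2Cl2, 0 °C
Reagents that add atoms: none
Why: Acid-catalysed methanolysis should remove the primary TBS ether far faster than the TBDPS ether, and the allylic bromide is stable to acid.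

Step 12
Reactants: 18 methyl (2E,6S)-7-[(2R)-4-(bromomethyl)-5-oxo-2,5-dihydrofuran-2-yl]-6-({[tert-butyl(diphenyl)silyl]oxy}methyl)-2-(2-hydroxyethyl)hept-2-enoate
Product: 19 methyl (2E,6S)-7-[(2R)-4-(bromomethyl)-5-oxo-2,5-dihydrofuran-2-yl]-6-({[tert-butyl(diphenyl)silyl]oxy}methyl)-2-(2-oxoethyl)hept-2-enoate
Conditions: Dess–Martin periodinane, NaHCO3, CH2Cl2, 0 °C; used at once
Reagents that add atoms: none
Why: Buffered Dess–Martin oxidation gives the β,γ-unsaturated C8 aldehyde without acid or base that could move the C1=C10 double bond into conjugation.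

Step 13
Reactants: 19 methyl (2E,6S)-7-[(2R)-4-(bromomethyl)-5-oxo-2,5-dihydrofuran-2-yl]-6-({[tert-butyl(diphenyl)silyl]oxy}methyl)-2-(2-oxoethyl)hept-2-enoate
Product: 21 methyl (3aR,4S,6E,10S,11aR)-10-({[tert-butyl(diphenyl)silyl]oxy}methyl)-4-hydroxy-3-methylidene-2-oxo-2,3,3a,4,5,8,9,10,11,11a-decahydrocyclodeca[b]furan-6-carboxylate (8α-alcohol), via allylchromium dichloride 20 (not isolated)
Conditions: CrCl2 (8 equiv), THF, 25 °C, 19 added over 10 h (final 2 mM); then aqueous pH 7 buffer
Reagents that add atoms: none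
Why: Two equivalents of CrCl2 reduce the allylic C13–Br bond of 19 to the allylchromium 20 (trivalent chromium on C13), which binds the C8 aldehyde oxygen and transfers the allyl unit through its γ-carbon C7 in a six-membered chair transition state, so that C7–C8 forms while the double bond moves from C7=C11 to the exocyclic C11=C13 position. The closest known reaction types are the Nozaki–Hiyama–Kishi macrocyclization of 2-(bromomethyl)alk-2-enoates onto aldehydes to give ten-membered germacrane rings and the chromium- or zinc-mediated addition of 3-(bromomethyl)furan-2(5H)-ones to aldehydes. The cyclodecene closes in a 10-exo-trig mode at the aldehyde carbon, and the lactone ring, already present, only gives up its endocyclic double bond. C7 is controlled by C6, because C8 should add to the butenolide face anti to the C5 chain, which gives the trans ring fusion (H6 β, H7 α). C8 is controlled by the chair, in which the endocyclic allyl unit is locked with C6 trans to the CH2Cr carbon and the C9 chain lies pseudo-equatorial, which should give the anti adduct with the hydroxyl α (4S), the epimer that step 14 inverts. The step needs ring closure to win over intermolecular coupling (slow addition at high dilution), γ- over α-attack (inherent to allylchromium reagents, and α-attack would require a twelve-membered ring) and reaction at the aldehyde only (allylchromium reagents leave the esters and the lactone untouched and are not basic enough to isomerize the β,γ-unsaturated aldehyde).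

Step 14
Reactants: 21 methyl (3aR,4S,6E,10S,11aR)-10-({[tert-butyl(diphenyl)silyl]oxy}methyl)-4-hydroxy-3-methylidene-2-oxo-2,3,3a,4,5,8,9,10,11,11a-decahydrocyclodeca[b]furan-6-carboxylate; 22 (2R)-2-methylbutanoic acid
Product: 23 methyl (3aS,4R,6E,10S,11aR)-10-({[tert-butyl(diphenyl)silyl]oxy}methyl)-3-methylidene-4-{[(2R)-2-methylbutanoyl]oxy}-2-oxo-2,3,3a,4,5,8,9,10,11,11a-decahydrocyclodeca[b]furan-6-carboxylate
Conditions: PPh3, diisopropyl azodicarboxylate (betaine preformed at 0 °C), then 21 and 22, toluene, 0 → 25 °C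
Reagents that add atoms: none
Why: Mitsunobu esterification displaces the activated C8 oxygen by the carboxylate in an SN2 step, which installs the side chain and inverts C8 from 4S to 4R (8β-acyloxy) in one operation without touching the stereocenter of the acid.

Step 15
Reactants: 23 methyl (3aS,4R,6E,10S,11aR)-10-({[tert-butyl(diphenyl)silyl]oxy}methyl)-3-methylidene-4-{[(2R)-2-methylbutanoyl]oxy}-2-oxo-2,3,3a,4,5,8,9,10,11,11a-decahydrocyclodeca[b]furan-6-carboxylate
Product: 24 methyl (3aS,4R,6E,10S,11aR)-10-(hydroxymethyl)-3-methylidene-4-{[(2R)-2-methylbutanoyl]oxy}-2-oxo-2,3,3a,4,5,8,9,10,11,11a-decahydrocyclodeca[b]furan-6-carboxylate (target)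
Conditions: HF·pyridine, pyridine, THF, 0 → 25 °C
Reagents that add atoms: none
Why: Fluoride cleaves the silyl ether under mildly acidic conditions that should leave the α-methylene lactone, both esters and the epimerizable side-chain center intact.

**Compound list**

1 | (5R)-5-(hydroxymethyl)oxolan-2-one | OC[C@H]1CCC(=O)O1 | starting material
2 | (2R)-5-oxooxolane-2-carbaldehyde | O=C[C@H]1CCC(=O)O1 | intermediate
3 | (5R)-5-ethenyloxolan-2-one | C=C[C@H]1CCC(=O)O1 | intermediate
4 | 2-(2-iodoethyl)-1,3-dioxolane | ICCC1OCCO1 | starting material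
5 | lithium (5R)-5-ethenyl-4,5-dihydrofuran-2-olate (lithium enolate of 3) | C=C[C@H]1CC=C(O[Li])O1 | intermediate
6 | (3S,5R)-3-[2-(1,3-dioxolan-2-yl)ethyl]-5-ethenyloxolan-2-one (3,5-trans) | C=C[C@H]1C[C@H](CCC2OCCO2)C(=O)O1 | intermediate
7 | (2S,4R)-2-[2-(1,3-dioxolan-2-yl)ethyl]hex-5-ene-1,4-diol | C=C[C@H](O)C[C@@H](CO)CCC1OCCO1 | intermediate
8 | (3R,5S)-6-{[tert-butyl(diphenyl)silyl]oxy}-5-[2-(1,3-dioxolan-2-yl)ethyl]hex-1-en-3-ol | C=C[C@H](O)C[C@@H](CO[Si](c1ccccc1)(c1ccccc1)C(C)(C)C)CCC1OCCO1 | intermediate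
9 | (4S,6R)-4-({[tert-butyl(diphenyl)silyl]oxy}methyl)-6-hydroxyoct-7-enal | C=C[C@H](O)C[C@@H](CO[Si](c1ccccc1)(c1ccccc1)C(C)(C)C)CCC=O | intermediate
10 | methyl 2-(triphenyl-λ5-phosphanylidene)acetate | COC(=O)C=P(c1ccccc1)(c1ccccc1)c1ccccc1 | starting material
11 | tert-butyl(2-iodoethoxy)dimethylsilane | CC(C)(C)[Si](C)(C)OCCI | starting material
12 | (4-{[tert-butyl(dimethyl)silyl]oxy}-1-methoxy-1-oxobutan-2-yl)triphenylphosphonium iodide | COC(=O)C(CCO[Si](C)(C)C(C)(C)C)[P+](c1ccccc1)(c1ccccc1)c1ccccc1.[I-] | intermediate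
13 | methyl 4-{[tert-butyl(dimethyl)silyl]oxy}-2-(triphenyl-λ5-phosphanylidene)butanoate | COC(=O)C(CCO[Si](C)(C)C(C)(C)C)=P(c1ccccc1)(c1ccccc1)c1ccccc1 | intermediate
14 | methyl (2E,6S,8R)-2-(2-{[tert-butyl(dimethyl)silyl]oxy}ethyl)-6-({[tert-butyl(diphenyl)silyl]oxy}methyl)-8-hydroxydeca-2,9-dienoate | C=C[C@H](O)C[C@@H](CO[Si](c1ccccc1)(c1ccccc1)C(C)(C)C)CC/C=C(/C(=O)OC)CCO[Si](C)(C)C(C)(C)C | intermediate
15 | 2-(bromomethyl)prop-2-enoic acid | C=C(CBr)C(=O)O | starting material
16 | methyl (2E,6S,8R)-8-{[2-(bromomethyl)prop-2-enoyl]oxy}-2-(2-{[tert-butyl(dimethyl)silyl]oxy}ethyl)-6-({[tert-butyl(diphenyl)silyl]oxy}methyl)deca-2,9-dienoate | C=C[C@H](OC(=O)C(=C)CBr)C[C@@H](CO[Si](c1ccccc1)(c1ccccc1)C(C)(C)C)CC/C=C(/C(=O)OC)CCO[Si](C)(C)C(C)(C)C | intermediate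
17 | methyl (2E,6S)-7-[(2R)-4-(bromomethyl)-5-oxo-2,5-dihydrofuran-2-yl]-2-(2-{[tert-butyl(dimethyl)silyl]oxy}ethyl)-6-({[tert-butyl(diphenyl)silyl]oxy}methyl)hept-2-enoate | O=C1O[C@H](C[C@@H](CO[Si](c2ccccc2)(c2ccccc2)C(C)(C)C)CC/C=C(/C(=O)OC)CCO[Si](C)(C)C(C)(C)C)C=C1CBr | intermediate
18 | methyl (2E,6S)-7-[(2R)-4-(bromomethyl)-5-oxo-2,5-dihydrofuran-2-yl]-6-({[tert-butyl(diphenyl)silyl]oxy}methyl)-2-(2-hydroxyethyl)hept-2-enoate | O=C1O[C@H](C[C@@H](CO[Si](c2ccccc2)(c2ccccc2)C(C)(C)C)CC/C=C(/C(=O)OC)CCO)C=C1CBr | intermediate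
19 | methyl (2E,6S)-7-[(2R)-4-(bromomethyl)-5-oxo-2,5-dihydrofuran-2-yl]-6-({[tert-butyl(diphenyl)silyl]oxy}methyl)-2-(2-oxoethyl)hept-2-enoate | O=C1O[C@H](C[C@@H](CO[Si](c2ccccc2)(c2ccccc2)C(C)(C)C)CC/C=C(/C(=O)OC)CC=O)C=C1CBr | intermediate
20 | allylchromium dichloride of 19 (bromine on C13 replaced by a CrCl2 unit, trivalent chromium) | O=C1O[C@H](C[C@@H](CO[Si](c2ccccc2)(c2ccccc2)C(C)(C)C)CC/C=C(/C(=O)OC)CC=O)C=C1C[Cr](Cl)Cl | intermediate
21 | methyl (3aR,4S,6E,10S,11aR)-10-({[tert-butyl(diphenyl)silyl]oxy}methyl)-4-hydroxy-3-methylidene-2-oxo-2,3,3a,4,5,8,9,10,11,11a-decahydrocyclodeca[b]furan-6-carboxylate (8α-alcohol, trans-fused) | C=C1C(=O)O[C@@H]2C[C@@H](CO[Si](c3ccccc3)(c3ccccc3)C(C)(C)C)CC/C=C(/C(=O)OC)C[C@H](O)[C@@H]12 | intermediate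
22 | (2R)-2-methylbutanoic acid | CC[C@@H](C)C(=O)O | starting material
23 | methyl (3aS,4R,6E,10S,11aR)-10-({[tert-butyl(diphenyl)silyl]oxy}methyl)-3-methylidene-4-{[(2R)-2-methylbutanoyl]oxy}-2-oxo-2,3,3a,4,5,8,9,10,11,11a-decahydrocyclodeca[b]furan-6-carboxylate | C=C1C(=O)O[C@@H]2C[C@@H](CO[Si](c3ccccc3)(c3ccccc3)C(C)(C)C)CC/C=C(/C(=O)OC)C[C@@H](OC(=O)[C@H](C)CC)[C@@H]12 | intermediate
24 | methyl (3aS,4R,6E,10S,11aR)-10-(hydroxymethyl)-3-methylidene-4-{[(2R)-2-methylbutanoyl]oxy}-2-oxo-2,3,3a,4,5,8,9,10,11,11a-decahydrocyclodeca[b]furan-6-carboxylate | C=C1C(=O)O[C@@H]2C[C@@H](CO)CC/C=C(/C(=O)OC)C[C@@H](OC(=O)[C@H](C)CC)[C@@H]12 | target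

**Step count and risks**

Total step count: 15. Longest linear sequence: 14 steps (steps 1–6 and 8–15, from 1 to 24); step 7 is a one-step side branch.

Steps most likely to fail:

1. Step 13. What may go wrong: the forming ten-membered ring may force the aldehyde to add through a boat-like arrangement (C9 chain over C6) instead of the chair, so that the C8 hydroxyl appears on the β face, alone or as part of a mixture. Fallback: the sequence sets out from 19 as before. The epimeric alcohol methyl (3aR,4R,6E,10S,11aR)-10-({[tert-butyl(diphenyl)silyl]oxy}methyl)-4-hydroxy-3-methylidene-2-oxo-2,3,3a,4,5,8,9,10,11,11a-decahydrocyclodeca[b]furan-6-carboxylate F1 already has the C8 configuration of the target. The inverting esterification is therefore replaced by acylation with retention: Steglich esterification of F1 with 22 (DCC, DMAP, CH2Cl2, 25 °C) should give 23, where the route is rejoined. A mixture of 21 and F1 would be separated and each epimer taken to 23 by its own esterification.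

2. Step 14. What may go wrong: the activated C8 oxygen may be lost by elimination toward C9, whose hydrogens are allylic to the enoate, or substitution may stall because the carboxylate has to enter between C6 and C11 on the lactone side of C8. Fallback: the sequence sets out from 21. Dess–Martin oxidation (NaHCO3, CH2Cl2, 0 °C) should give the C8 ketone methyl (3aS,6E,10S,11aR)-10-({[tert-butyl(diphenyl)silyl]oxy}methyl)-3-methylidene-2,4-dioxo-2,3,3a,4,5,8,9,10,11,11a-decahydrocyclodeca[b]furan-6-carboxylate F2, kept cold and neutral so that H7 is not enolized. Luche reduction (NaBH4, CeCl3·7H2O, MeOH, −78 °C) should deliver hydride from the face next to H7, away from the lactone ring, without conjugate reduction of the methylene lactone, and give the 8β-alcohol F1. Steglich acylation of F1 with 22 then comes back to the route at 23.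

3. Step 3. What may go wrong: the unactivated iodide may substitute too slowly, so that proton exchange between enolate and product, double alkylation, elimination of HI from the iodide and erosion of the trans preference compete. Fallback: the sequence sets out from 3. The enolate 5 is alkylated with allyl bromide, a fast and trans-selective electrophile, to (3S,5R)-5-ethenyl-3-(prop-2-en-1-yl)oxolan-2-one F3. Hydroboration with 9-BBN, which should prefer the allyl group over the vinyl group that is deactivated and shielded by the allylic ring oxygen, followed by NaBO3·4H2O, gives (3S,5R)-5-ethenyl-3-(3-hydroxypropyl)oxolan-2-one F4. Dess–Martin oxidation gives 3-[(3S,5R)-5-ethenyl-2-oxooxolan-3-yl]propanal F5. Acetalization with ethylene glycol (pyridinium p-toluenesulfonate, benzene, reflux with water removal) gives 6, where the route is rejoined.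

**Further compounds**

F1 | step 13 | methyl (3aR,4R,6E,10S,11aR)-10-({[tert-butyl(diphenyl)silyl]oxy}methyl)-4-hydroxy-3-methylidene-2-oxo-2,3,3a,4,5,8,9,10,11,11a-decahydrocyclodeca[b]furan-6-carboxylate (8β-alcohol) | C=C1C(=O)O[C@@H]2C[C@@H](CO[Si](c3ccccc3)(c3ccccc3)C(C)(C)C)CC/C=C(/C(=O)OC)C[C@@H](O)[C@@H]12
F2 | step 14 | methyl (3aS,6E,10S,11aR)-10-({[tert-butyl(diphenyl)silyl]oxy}methyl)-3-methylidene-2,4-dioxo-2,3,3a,4,5,8,9,10,11,11a-decahydrocyclodeca[b]furan-6-carboxylate | C=C1C(=O)O[C@@H]2C[C@@H](CO[Si](c3ccccc3)(c3ccccc3)C(C)(C)C)CC/C=C(/C(=O)OC)CC(=O)[C@@H]12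
F3 | step 3 | (3S,5R)-5-ethenyl-3-(prop-2-en-1-yl)oxolan-2-one | C=C[C@H]1C[C@H](CC=C)C(=O)O1
F4 | step 3 | (3S,5R)-5-ethenyl-3-(3-hydroxypropyl)oxolan-2-one | C=C[C@H]1C[C@H](CCCO)C(=O)O1
F5 | step 3 | 3-[(3S,5R)-5-ethenyl-2-oxooxolan-3-yl]propanal | C=C[C@H]1C[C@H](CCC=O)C(=O)O1
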